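## Retrosynthetic overview

1. Ring C is made last. The tertiary carbinol C–O bond comes from para-hydroxylative dearomatisation of a phenol (key step), followed by hydrogenation of the disubstituted enone C=C; ring C is carried as an anisole until then.
2. Nine-membered ring: the C8–CH2 bond is closed by trivalent-titanium radical opening of a spiro-epoxide onto an N-tethered vinyl ketone (new step). The tether is attached by aza-Michael addition (C–N) of the lactam to a masked divinyl ketone.
3. Lactam: formaldehyde/ammonia annulation (two C–N bonds) of a 2-tetralone β-keto ester. Ring A (cyclopentane): Pd-catalysed ester α-arylation.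
4. Quaternary benzylic carbon: catalytic asymmetric Michael addition of the β-keto ester to methyl acrylate; starting material 5-methoxy-2-tetralone.
5. Ring order: arene and ring B (bought) → lactam → ring A → nine-membered ring → ring C (dearomatised last).

Assumption: the two enolisable stereocentres (ester-bearing C2, and the methyl-bearing carbon α to the ring ketone) have the target configuration as their thermodynamic minimum, so they are set by equilibration.

Locants: tetralins use naphthalene numbering. From compound 9 on, the carbocyclic core uses acenaphthylene numbering (C1, C2, C2a, C3–C5, C5a, C6–C8, C8a, C8b); the lactam is the bridge C8a–C(=O)–N–CH2–C7.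

## Route

Step 1
Reactants: 1 5-methoxy-2-tetralone
Product: 2 methyl 5-methoxy-2-oxo-1,2,3,4-tetrahydronaphthalene-1-carboxylate
Conditions: NaH, (MeO)2CO, THF, 65 °C; then aq. HCl
Reagents that add atoms: dimethyl carbonate, COC(=O)OC
Why: Claisen-type C-acylation of the sodium enolate at the doubly activated benzylic C1 (the usual site for 2-tetralones); the product is an enolised β-keto ester, so no stereocentre matters yet.

Step 2
Reactants: 2 methyl 5-methoxy-2-oxo-1,2,3,4-tetrahydronaphthalene-1-carboxylate, 3 methyl acrylate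
Product: 4 methyl (1R)-5-methoxy-1-(3-methoxy-3-oxopropyl)-2-oxo-1,2,3,4-tetrahydronaphthalene-1-carboxylate
Conditions: N-(9-anthracenylmethyl)cinchoninium or -cinchonidinium bromide (10 mol %; whichever pseudo-enantiomeric salt leads to the 1R adduct), K2CO3 (10 mol %), toluene, −20 °C
Reagents that add atoms: none
Why: Phase-transfer-catalysed asymmetric Michael addition, in which the chiral ammonium–enolate ion pair shields one face of the planar enolate and sets the quaternary C1 as (R), the only centre set by a catalyst.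

Step 3
Reactants: 4 methyl (1R)-5-methoxy-1-(3-methoxy-3-oxopropyl)-2-oxo-1,2,3,4-tetrahydronaphthalene-1-carboxylate
Product: 7 bridged keto-lactam propanoate, via methylidene ketone 5 (not isolated), via aminomethyl ketone 6 (not isolated)
Conditions: (CH2O)n, i-Pr2NH·CF3CO2H, THF, 65 °C; then NH3 (7 M in MeOH), 60 °C
Reagents that add atoms: paraformaldehyde (formaldehyde), C=O; ammonia, N
Why: Mannich-type α-methylenation at the only enolisable carbon (C3), aza-Michael addition of ammonia and lactamisation onto the C1 ester; C3 is epimerisable and only the epimer with CH2NH2 cis to the ester can close the bridge, which fixes (3R).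

Step 4
Reactants: 7 bridged keto-lactam propanoate
Product: 8 8-bromo keto-lactam propanoate
Conditions: NBS, MeCN, 0 °C → rt
Reagents that add atoms: N-bromosuccinimide, O=C1CCC(=O)N1Br
Why: Electrophilic aromatic bromination para to the methoxy group (C8), the position needed for ring A; the bridged ketone cannot enolise, so no α-bromination competes.

Step 5
Reactants: 8 8-bromo keto-lactam propanoate
Product: 9 tetracyclic keto-lactam ester, methyl (2R,7R,8aR)-5-methoxy-8-oxo-8a,7-(carbonyliminomethylene)-1,2,6,7,8,8a-hexahydroacenaphthylene-2-carboxylate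
Conditions: Pd(OAc)2 (5 mol %), P(t-Bu)3·HBF4 (10 mol %), LiN(SiMe3)2 (3 equiv), toluene, 60 °C; then KOt-Bu (10 mol %), t-BuOH/THF, rt
Reagents that add atoms: none
Why: Buchwald–Hartwig-type intramolecular Pd-catalysed α-arylation of the ester enolate closes ring A; the new benzylic ester centre C2 is epimerisable and is equilibrated anti to the angular lactam carbonyl (2R).

Step 6
Reactants: 9 tetracyclic keto-lactam ester
Product: 10 spiro-epoxide of 9 at C8 (both C8 epimers)
Conditions: Me3SI, KN(SiMe3)2, THF, −10 °C → rt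
Reagents that add atoms: trimethylsulfonium iodide, C[S+](C)C.[I-]
Why: Corey–Chaykovsky epoxidation of the strained, non-enolisable bridged ketone; the epoxide configuration is irrelevant because C8 becomes a planar radical in step 9.

Step 7
Reactants: 11 3-methylbut-3-en-2-one
Product: 12 5-(dimethylamino)-2-methylpent-1-en-3-one
Conditions: Me2NH·HCl, (CH2O)n, HCl (cat.), EtOH, 80 °C; then aq. NaOH, 0 °C (used at once)
Reagents that add atoms: paraformaldehyde (formaldehyde), C=O; dimethylamine hydrochloride, CNC.Cl
Why: Mannich reaction at the only enolisable carbon (the methyl group) gives a divinyl ketone whose vinyl end is masked as a β-amino ketone while the isopropenyl end stays free.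

Step 8
Reactants: 10 spiro-epoxide of 9, 12 5-(dimethylamino)-2-methylpent-1-en-3-one
Product: 15 N-(2-methyl-3-oxopent-4-en-1-yl) epoxy-lactam, via Mannich-base adduct 13 (not isolated), via ammonium iodide 14 (not isolated)
Conditions: Cs2CO3 (20 mol %), MeCN, 40 °C; then MeI, rt; then K2CO3, CH2Cl2/H2O, rt
Reagents that add atoms: none
Why: Base-catalysed aza-Michael addition of the lactam N–H to the free isopropenyl ketone puts N on the methyl-branched side (C–N bond), and Hofmann-type elimination of the Mannich-base methiodide then unmasks the vinyl ketone; the side-chain methyl centre is formed unselectively here.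

Step 9
Reactants: 15 N-(2-methyl-3-oxopent-4-en-1-yl) epoxy-lactam
Product: 18 hexacyclic aryl methyl ether acetate, via primary alcohol 16 (not isolated), via acetate epimer mixture 17 (not isolated)
Conditions: Cp2TiCl2 (20 mol %), Zn, 2,4,6-collidine·HCl, THF (0.005 M), rt; then Ac2O, Et3N, DMAP; then TsOH·H2O (cat.), CHCl3, 40 °C
Reagents that add atoms: acetic anhydride, CC(=O)OC(C)=O
Why: Proposed new method: Cp2TiCl (trivalent titanium, formed from Cp2TiCl2 and Zn) opens either epoxide epimer homolytically to the same planar tertiary C8 radical carrying a CH2O–Ti arm, which adds 9-endo to the terminal carbon of the vinyl ketone held over the lactam face by the N-tether, and the α-keto radical is reduced to a titanium enolate and protonated by collidinium, so the chain ends syn to N and CH2O anti (8R); acetylation and acid equilibration of the α-methyl ketone centre follow; the closest known reaction type is the Nugent–RajanBabu/Gansäuer epoxide-opening radical cyclisation and Giese addition, so far shown for three- to seven-membered rings.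

Step 10
Reactants: 18 hexacyclic aryl methyl ether acetate
Product: 19 hexacyclic phenol acetate
Conditions: BCl3, n-Bu4NI, CH2Cl2, −78 → 0 °C; then H2O
Reagents that add atoms: none
Why: Lewis acid/iodide cleavage of the aryl methyl ether (SN2 at the methyl group); methyl ester, acetate, ketone and lactam survive at low temperature.

Step 11
Reactants: 19 hexacyclic phenol acetate
Product: 20 cross-conjugated 2a-hydroxy dienone (p-quinol)
Conditions: PhI(OAc)2, MeCN/H2O (3:1), 0 °C
Reagents that add atoms: water, O
Why: Oxidative hydroxylative dearomatisation of a para-substituted phenol forms the key C–O bond; water attacks C2a of the phenoxenium ion anti to the C2 ester and to the C8 bridge carrying CH2OAc, giving the (2aS) carbinol syn to the lactam carbonyl.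

Step 12
Reactants: 20 cross-conjugated 2a-hydroxy dienone
Product: 21 target CNP0211170.1
Conditions: H2 (1 atm), RhCl(PPh3)3 (10 mol %), benzene/EtOH (1:1), rt
Reagents that add atoms: none
Why: Homogeneous hydrogenation with RhCl(PPh3)3 reduces the disubstituted enone C=C and leaves the tetrasubstituted one, as in steroidal 1,4-dien-3-ones → 4-en-3-ones; neutral conditions keep the β-hydroxy ester and both enolisable centres intact.

## Compound list

1 | 5-methoxy-3,4-dihydronaphthalen-2(1H)-one (5-methoxy-2-tetralone) | COc1cccc2c1CCC(=O)C2 | starting material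
2 | methyl 5-methoxy-2-oxo-1,2,3,4-tetrahydronaphthalene-1-carboxylate (racemic, largely enol) | COC(=O)C1C(=O)CCc2c1cccc2OC | intermediate
3 | methyl prop-2-enoate (methyl acrylate) | C=CC(=O)OC | starting material
4 | methyl (1R)-5-methoxy-1-(3-methoxy-3-oxopropyl)-2-oxo-1,2,3,4-tetrahydronaphthalene-1-carboxylate | COC(=O)CC[C@@]1(C(=O)OC)c2cccc(OC)c2CCC1=O | intermediate
5 | methyl (1R)-5-methoxy-1-(3-methoxy-3-oxopropyl)-3-methylidene-2-oxo-1,2,3,4-tetrahydronaphthalene-1-carboxylate (not isolated) | COC(=O)CC[C@@]1(C(=O)OC)c2cccc(OC)c2CC(=C)C1=O | intermediate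
6 | methyl (1R)-3-(aminomethyl)-5-methoxy-1-(3-methoxy-3-oxopropyl)-2-oxo-1,2,3,4-tetrahydronaphthalene-1-carboxylate (C3 epimers, not isolated) | COC(=O)CC[C@@]1(C(=O)OC)c2cccc(OC)c2CC(CN)C1=O | intermediate
7 | methyl 3-[(1R,3R)-5-methoxy-2-oxo-1,3-(carbonyliminomethylene)-1,2,3,4-tetrahydronaphthalen-1-yl]propanoate (C1 and C3 bridged by C(=O)–NH–CH2, carbonyl on C1; C2 ketone) | COC(=O)CC[C@@]12C(=O)NC[C@@H](Cc3c1cccc3OC)C2=O | intermediate
8 | methyl 3-[(1R,3R)-8-bromo-5-methoxy-2-oxo-1,3-(carbonyliminomethylene)-1,2,3,4-tetrahydronaphthalen-1-yl]propanoate | COC(=O)CC[C@@]12C(=O)NC[C@@H](Cc3c1c(Br)ccc3OC)C2=O | intermediate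
9 | methyl (2R,7R,8aR)-5-methoxy-8-oxo-8a,7-(carbonyliminomethylene)-1,2,6,7,8,8a-hexahydroacenaphthylene-2-carboxylate | COC(=O)[C@@H]1C[C@@]23C(=O)NC[C@@H](Cc4c2c1ccc4OC)C3=O | intermediate
10 | methyl (2R,7R,8aR)-5-methoxy-8a,7-(carbonyliminomethylene)-1,2,6,7-tetrahydro-8aH-spiro[acenaphthylene-8,2'-oxirane]-2-carboxylate (both C8 epimers) | COC(=O)[C@@H]1C[C@@]23C(=O)NC[C@@H](Cc4c2c1ccc4OC)C35CO5 | intermediate
11 | 3-methylbut-3-en-2-one | CC(=O)C(C)=C | starting material
12 | 5-(dimethylamino)-2-methylpent-1-en-3-one | CN(C)CCC(=O)C(C)=C | intermediate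
13 | N-[5-(dimethylamino)-2-methyl-3-oxopentyl] derivative of 10 (side-chain and C8 epimers, not isolated) | COC(=O)[C@@H]1C[C@@]23C(=O)N(CC(C)C(=O)CCN(C)C)C[C@@H](Cc4c2c1ccc4OC)C35CO5 | intermediate
14 | trimethylammonium iodide of 13 (not isolated) | COC(=O)[C@@H]1C[C@@]23C(=O)N(CC(C)C(=O)CC[N+](C)(C)C)C[C@@H](Cc4c2c1ccc4OC)C35CO5.[I-] | intermediate
15 | N-(2-methyl-3-oxopent-4-en-1-yl) derivative of 10 (side-chain and C8 epimers) | COC(=O)[C@@H]1C[C@@]23C(=O)N(CC(C)C(=O)C=C)C[C@@H](Cc4c2c1ccc4OC)C35CO5 | intermediate
16 | hexacyclic alcohol: (2R,7S,8R,8aR) core of 9 with C8 bearing CH2OH and the ring N–CH2–CH(CH3)–C(=O)–CH2–CH2–C8 closed; 5-OMe; CH(CH3) epimers (not isolated) | COC(=O)[C@@H]1C[C@@]23C(=O)N4C[C@@H](Cc5c2c1ccc5OC)[C@]3(CO)CCC(=O)C(C)C4 | intermediate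
17 | acetate of 16, CH(CH3) epimers (not isolated) | COC(=O)[C@@H]1C[C@@]23C(=O)N4C[C@@H](Cc5c2c1ccc5OC)[C@]3(COC(C)=O)CCC(=O)C(C)C4 | intermediate
18 | acetate of 16 with (R)-CH(CH3); (2R,7S,8R,8aR) | COC(=O)[C@@H]1C[C@@]23C(=O)N4C[C@@H](Cc5c2c1ccc5OC)[C@]3(COC(C)=O)CCC(=O)[C@H](C)C4 | intermediate
19 | 5-hydroxy analogue of 18 (phenol); (2R,7S,8R,8aR), side chain (R) | COC(=O)[C@@H]1C[C@@]23C(=O)N4C[C@@H](Cc5c2c1ccc5O)[C@]3(COC(C)=O)CCC(=O)[C@H](C)C4 | intermediate
20 | (2R,2aS,7S,8R,8aS)-2a-hydroxy-5-oxo-3,4-didehydro analogue of the target (cyclohexa-2,5-dienone ring C), side chain (R) | COC(=O)[C@@H]1C[C@@]23C(=O)N4C[C@@H](CC5=C2[C@]1(O)C=CC5=O)[C@]3(COC(C)=O)CCC(=O)[C@H](C)C4 | intermediate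
21 | CNP0211170.1; (2R,2aS,7S,8R,8aS), side chain (R) | COC(=O)[C@@H]1C[C@@]23C(=O)N4C[C@@H](CC5=C2[C@]1(O)CCC5=O)[C@]3(COC(C)=O)CCC(=O)[C@H](C)C4 | target

## Step count and risks

Total steps: 12. Longest linear sequence: 11 (steps 1–6 and 8–12; step 7 makes the side-chain reagent).

Steps most likely to fail:

**Step 9 (the proposed new step).** Nine-membered radical closure at a quaternary centre is unprecedented; the radical may be reduced or the enone may be attacked by the titanium reagent first. The fallback sets out from 10 and 12 and comes back at 17; it makes the C8–C bond first and closes the ring through the C–N bond. Quaternisation of 12 with MeI gives trimethyl(4-methyl-3-oxopent-4-en-1-yl)ammonium iodide F1, and K2CO3 eliminates it to 2-methylpenta-1,4-dien-3-one F2. The known intermolecular Nugent–RajanBabu coupling of 10 with F2 (Cp2TiCl2, Zn, THF; the radical adds to the unsubstituted vinyl end) gives the C8-hydroxymethyl C8-(4-methyl-3-oxopent-4-enyl) lactam F3 as both C8 epimers. Acetylation and chromatography give the (8R) acetate F4, which has the chain syn to N–H. Cs2CO3-catalysed intramolecular aza-Michael addition of the lactam N–H to the isopropenyl ketone then gives 17. This fallback loses the C8 epimer that cannot cyclise.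

**Step 8.** The benzylic ester C–H of 10 is about as acidic as the lactam N–H, so C-alkylation may compete with the aza-Michael addition. The fallback sets out from 9 and comes back at 15; it is base-free at the N-alkylation stage. Wittig methylenation (Ph3P=CH2) gives the 8-methylidene lactam F5. Treatment with (CH2O)n and Me3SiCl gives the N-(chloromethyl) lactam F6. ZnBr2-catalysed amidoalkylation of 3-(trimethylsilyloxy)penta-1,3-diene F7 (from pent-1-en-3-one, Me3SiCl, Et3N, NaI) gives the N-(2-methyl-3-oxopent-4-en-1-yl) methylidene lactam F8. Epoxidation of the exocyclic alkene with m-CPBA (the vinyl ketone is inert) gives 15.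

**Step 11.** The phenoxenium ion may lose the acidic benzylic C2–H to give a quinone methide instead of taking up water. The fallback sets out from 19 and comes back at 20; it avoids cationic intermediates. Dye-sensitised photo-oxygenation (O2, rose bengal, hν, MeOH) gives the 2a-hydroperoxy dienone F9, and Me2S reduces it to 20.

Further compounds
F1 | step 9 | trimethyl(4-methyl-3-oxopent-4-en-1-yl)ammonium iodide | C=C(C)C(=O)CC[N+](C)(C)C.[I-]
F2 | step 9 | 2-methylpenta-1,4-dien-3-one | C=CC(=O)C(C)=C
F3 | step 9 | C8-hydroxymethyl C8-(4-methyl-3-oxopent-4-enyl) N–H lactam (C8 epimers) | COC(=O)[C@@H]1C[C@@]23C(=O)NC[C@@H](Cc4c2c1ccc4OC)C3(CO)CCC(=O)C(C)=C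
F4 | step 9 | (8R) acetate of F3 | COC(=O)[C@@H]1C[C@@]23C(=O)NC[C@@H](Cc4c2c1ccc4OC)[C@]3(COC(C)=O)CCC(=O)C(C)=C
F5 | step 8 | 8-methylidene analogue of 9 | COC(=O)[C@@H]1C[C@@]23C(=O)NC[C@@H](Cc4c2c1ccc4OC)C3=C
F6 | step 8 | N-(chloromethyl) derivative of F5 | COC(=O)[C@@H]1C[C@@]23C(=O)N(CCl)C[C@@H](Cc4c2c1ccc4OC)C3=C
F7 | step 8 | 3-(trimethylsilyloxy)penta-1,3-diene | CC=C(O[Si](C)(C)C)C=C
F8 | step 8 | N-(2-methyl-3-oxopent-4-en-1-yl) derivative of F5 (side-chain epimers) | COC(=O)[C@@H]1C[C@@]23C(=O)N(CC(C)C(=O)C=C)C[C@@H](Cc4c2c1ccc4OC)C3=C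
F9 | step 11 | 2a-hydroperoxy analogue of 20 | COC(=O)[C@@H]1C[C@@]23C(=O)N4C[C@@H](CC5=C2[C@]1(OO)C=CC5=O)[C@]3(COC(C)=O)CCC(=O)[C@H](C)C4
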